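**The flask.** Follow one molecule of starting material through the violet flask.

in all of them: starting material 0.21 M
- violet: reagent 1.1 equiv; temperature 80 °C; the very flask that is asked about, followed so far
- amber: reagent 2.2 equiv; temperature 86 °C; run made earlier
- flask: reagent 1.10 equiv; temperature 80 °C; time 50 min

| run | time / min | target / % | starting material / % |
|---|---|---|---|
| violet | 3.00 | 35.7 | 40.3 |
| violet | 10.0 | 49.7 | 25.8 |
| violet | 20.0 | 53.4 | 19.4 |
| violet | 25.0 | 57.5 | 18.1 |
| violet | 40.0 | 55.0 | 16.3 |
| violet | 50.0 | 55.1 | 16.2 |
| amber | 3.00 | 38.5 | 5.4 |
| amber | 5.00 | 44.3 | 2.1 |
| amber | 8.00 | 44.8 | 0.2 |
| amber | 12.0 | 43.6 | 0.9 |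
| amber | 20.0 | 42.7 | 0 |
| amber | 40.0 | 41.7 | 0 |

(standard deviation of a reading: 1 percentage point)

- north-east: at 50 min take out 90% of the target then present, then wait 15 min
- south: at 50 min add reagent, 100% of the amount charged, then wait 15 min
- south-east: at 50 min raise the temperature by 25 K, then wait 15 min
- east: change nothing and wait 15 min more

- target taken out counts as made
- additions bring no volume worth counting

* target, in percent of the starting material first charged, at 50 min
* which option adds most target ("none" when 2 percentage points or less is all one gets) (north-east / south / south-east / east / none)
* target present, with what was taken out counted in, in percent of the starting material first charged, after north-east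
* target present, with what was taken out counted in, in percent of the starting material first charged, after east

**The pace.** I began with rates. In the violet run the starting material went at 0.199 min⁻¹ of its charge over the first 3.00 min. Between 25.0 min and 40.0 min it went at 0.00120 min⁻¹, a rough reading. That is a slowing by a factor of 166. The fall in starting material gives a factor of 4.08, which leaves 40.7 for something else. I took that to be reagent, the limiting reagent.

**The balance.** I counted one reagent for each target and two for each missing molecule. At 50.0 min the violet readings then put the use at 1.12 equiv, beside the 1.1 equiv charged, and each reading carries a scatter of 1 percentage point.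

**The fork.** In its first 3.00 min the violet run made 35.7% of target and lost 24.0% to the other path, at a mean reagent of 0.682 equiv. I supposed the odds for target fall as reagent rises. At 0.21 M that gives the even level, the amount of reagent at which a molecule has equal chances of target and side product: 1.01 equiv. It is a selectivity factor with reagent inside. The chance of target is the even level over the even level plus the reagent. The amber run, at 86 °C and with 2.2 equiv, reckoned the same way, gave 0.993 equiv.

**My reckoning.** I expected about 55.0% now. South restores the reagent, and I put the mean life of the starting material then at about 2.18 min, shorter than 15 min. The chance is 0.480, so the 16.2% remaining should give 7.8 points. The other options add no reagent.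

**The result.** The forecast gave 55.4%, 55.6% after north-east, 55.5% after east, and chose south, on a reading that “points to reagent running out”. The flask held 56.0%, with 0.422% of its reagent free. It gave 56.3% after north-east and 55.8% after east, and the best option was south: the changes were 7.7 points for south, 0.22 points for north-east, −0.27 points for east and −5.3 points for south-east.

    target → over-reaction product (k = 1.09 × 10⁻⁵ s⁻¹, Ea = 106 kJ mol⁻¹)
    starting material + reagent → target (k = 0.0305 M⁻¹ s⁻¹, Ea = 57.0 kJ mol⁻¹)
    starting material + 2 reagent → side product (k = 0.145 M⁻² s⁻¹, Ea = 55.0 kJ mol⁻¹)
    (constants at 80 °C)

**The reason.** The path to side product is the main reason for the missing target: without it the flask stands at 95.6%, against 56.0%. South's gain, set against the 16.4% of starting material in the flask at 50.0 min, comes to a share of 0.470. The same flask charged with 2.80 equiv of reagent fell to 41.0% of its own charge of reagent, a midpoint of 1.97 equiv. That midpoint gives a chance of 0.339, and that second flask held 33.7% of target.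

(The earlier runs and the new flask come from a simulation with made-up constants, noise included.)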